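Retrosynthesis: the first cut is the C8–C9 bond between the exocyclic vinyl carbon on ring C5 and the side-chain ketone carbon, giving a ring vinylstannane and an S-phenyl thioester. The ring half is then cut at the C6–O acyl bond, the C6–O bond, the C8–Sn bond (back to an enol triflate and a C5 acetyl group, i.e. the ozonized isopropenyl of carvone) and the epoxide; the chain half at its C–S bond and its C=C bond (cross-metathesis).
Forward: no ring is built. The six-membered ring of (R)-carvone is carried through (C1 reduction, C2–C3 epoxidation, silylation, ozonolysis, enol triflate, stannane, C1 back to the ketone, C6 hydroxylation, tigloylation), the acyl chain is made in two steps, and the halves are joined in the last step.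
Stereochemistry: C5 is bought with (R)-carvone. A temporary C1 carbinol, set cis to the C5 substituent by Luche reduction, directs the epoxide oxygen to that same face (C2, C3); nucleophilic epoxidation of the enone would go to the other face. C6 is set by enolate hydroxylation anti to the C5 substituent and the epoxide; the E enone comes from metathesis and the E tiglate from tigloyl chloride.
Enabling feature: C8 is an sp2 carbon outside the ring that carries only ring C5 and the =CH2 group, so it is the carbonyl carbon of a methyl ketone in disguise and can bear tin. C9 lies outside the epoxycyclohexanone ring (C1–C6), so a neutral Pd/Cu thioester–stannane ketone synthesis can deliver the whole cross-conjugated dienone, with the tertiary alcohol unprotected, after every base- or oxidant-dependent operation is over.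

Key step: step 13

Remark: ring carbons are numbered as in carvone (C1 carbonyl, C2 methyl-bearing, C5 chain-bearing, C6 tiglate-bearing) and the chain is C8 (vinyl carbon on C5), C9 (ketone), C10=C11, C12 (carbinol); β is the ring face of the C5 substituent. The target is read as 2β,3β-epoxide, 6α-(E)-2-methylbut-2-enoate (tiglate), i.e. 2S,3S,5S,6S in this numbering, which corresponds to the C5 configuration of (R)-carvone.

Step 1
Reactants: 1 (R)-(−)-carvone
Product: 2 (1R,5R)-cis-carveol
Conditions: NaBH4, CeCl3·7H2O, MeOH, −78 to 0 °C
Reagents that add atoms: none
Why: Luche reduction: the cerium-activated carbonyl takes hydride 1,2 and from the axial direction of the half-chair with the isopropenyl group equatorial, which should give the C1 carbinol cis to the C5 substituent (β-OH) and leave both alkenes untouched.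

Step 2
Reactants: 2 (1R,5R)-cis-carveol
Product: 3 2β,3β-epoxy-cis-carveol
Conditions: VO(acac)2 (cat.), t-BuOOH, CH2Cl2, 0 °C to rt
Reagents that add atoms: tert-butyl hydroperoxide, CC(C)(C)OO
Why: Vanadium-catalysed hydroxyl-directed epoxidation: the peroxide is delivered within the vanadate ester of the C1 hydroxyl to the same (β) face of the C2=C3 bond, which sets C2 and C3 cis to the C5 substituent, while the isopropenyl alkene, having no directing hydroxyl, should not react.

Step 3
Reactants: 3 2β,3β-epoxy-cis-carveol
Product: 4 C1 tert-butyldimethylsilyl ether of 3
Conditions: TBSCl, imidazole, DMAP (cat.), DMF, rt to 40 °C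
Reagents that add atoms: tert-butyldimethylsilyl chloride, CC(C)(C)[Si](C)(C)Cl
Why: Standard imidazole-promoted silylation of a secondary alcohol, neutral toward the epoxide; the silyl ether keeps C1 from being an enolizable ketone or an acidic hydroxyl during steps 4 to 6.

Step 4
Reactants: 4 C1 tert-butyldimethylsilyl ether of 3
Product: 6 C5 acetyl compound (methyl ketone), via secondary ozonide 5 (not isolated)
Conditions: O3, CH2Cl2, −78 °C; then PPh3, −78 °C to rt
Reagents that add atoms: ozone, [O-][O+]=O
Why: Ozonolysis with reductive work-up: the isopropenyl group is the only C=C bond in 4, the ozonide is cleaved by the phosphine to the C5 acetyl group and formaldehyde, and the neutral conditions should leave the now enolizable C5 centre, the epoxide and the silyl ether as they are.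

Step 5
Reactants: 6 C5 acetyl compound (methyl ketone)
Product: 8 terminal enol triflate, via potassium enolate 7 (not isolated)
Conditions: KHMDS, THF, −78 °C (ketone added to the base); then PhNTf2, −78 to 0 °C
Reagents that add atoms: N-phenylbis(trifluoromethanesulfonimide), O=S(=O)(N(c1ccccc1)S(=O)(=O)C(F)(F)F)C(F)(F)F; potassium bis(trimethylsilyl)amide, C[Si](C)(C)[N-][Si](C)(C)C.[K+] (supplies only the potassium of 7)
Why: Kinetic enolate O-triflation: the bulky amide base at −78 °C removes a proton from the unhindered CH3 and not from the tertiary C5–H, so the terminal enol triflate should form and C5, which is never part of an enolate, keeps its configuration.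

Step 6
Reactants: 8 terminal enol triflate
Product: 9 C8 trimethylstannyl alkene (silyl ether)
Conditions: (Me3Sn)2, Pd(PPh3)4 (cat.), LiCl, THF, 60 °C
Reagents that add atoms: hexamethylditin, C[Sn](C)(C)[Sn](C)(C)C
Why: Palladium-catalysed stannylation of an enol triflate with a distannane (Stille-type): oxidative addition into the C8–O bond, chloride-assisted transmetalation with the ditin and reductive elimination put tin on C8 without moving the double bond, and the epoxy silyl ether is inert to Pd(0).

Step 7
Reactants: 9 C8 trimethylstannyl alkene (silyl ether)
Product: 10 vinylstannane epoxy alcohol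
Conditions: TBAF, THF, 0 °C to rt
Reagents that add atoms: none
Why: Fluoride desilylation driven by the Si–F bond: the vinyl–tin bond should not be cleaved by fluoride under these conditions, and the C1 alkoxide, being cis to the epoxide, cannot open it by backside attack (no Payne rearrangement).

Step 8
Reactants: 10 vinylstannane epoxy alcohol
Product: 11 vinylstannane epoxy ketone
Conditions: Dess–Martin periodinane, NaHCO3, CH2Cl2, 0 °C to rt
Reagents that add atoms: none
Why: Dess–Martin oxidation of the secondary carbinol under bicarbonate buffer: a hypervalent-iodine oxidation that is neither basic nor strongly acidic, which should spare the vinylstannane and give the α,β-epoxy ketone in which C2 is quaternary, so that only C6 can later be enolized.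

Step 9
Reactants: 11 vinylstannane epoxy ketone
Product: 13 6α-hydroxy ketone, via sodium enolate 12 (not isolated)
Conditions: NaHMDS, THF, −78 °C; then 2-(phenylsulfonyl)-3-phenyloxaziridine, −78 °C; then AcOH (1.1 equiv), −78 °C
Reagents that add atoms: 2-(phenylsulfonyl)-3-phenyloxaziridine, O=S(=O)(c1ccccc1)N1OC1c1ccccc1; sodium bis(trimethylsilyl)amide, C[Si](C)(C)[N-][Si](C)(C)C.[Na+] (supplies only the sodium of 12)
Why: Enolate hydroxylation with an N-sulfonyloxaziridine (Davis oxidation): enolization can only occur toward C6, and the oxidant should approach the enolate on the α face, opposite both the neighbouring C5 substituent and the epoxide oxygen, which sets the C6 hydroxyl trans to the C5 group, while the oxaziridine is too weak an electrophile to touch the vinylstannane.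

Step 10
Reactants: 13 6α-hydroxy ketone
Product: 14 6α-tiglate (ring half)
Conditions: tigloyl chloride, pyridine, DMAP (cat.), CH2Cl2, 0 °C
Reagents that add atoms: (E)-2-methylbut-2-enoyl chloride (tigloyl chloride), C/C=C(\C)C(=O)Cl
Why: Pyridine/DMAP acylation of the secondary alcohol with the acid chloride: the C6–O bond is not broken, so C6 keeps its configuration and the E geometry of the tigloyl group is carried over, and the acid chloride does not react with the vinylstannane in the absence of palladium.

Step 11
Reactants: 15 2-methylbut-3-en-2-ol (3 equiv); 16 acrylic acid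
Product: 17 (E)-4-hydroxy-4-methylpent-2-enoic acid
Conditions: Hoveyda–Grubbs II (3 mol%), CH2Cl2, 40 °C
Reagents that add atoms: none
Why: Olefin cross-metathesis between a hindered tertiary allylic alcohol (slow to homodimerize) and an electron-poor acrylic partner: ethylene is lost and the conjugated disubstituted alkene should form under thermodynamic control as the E isomer.

Step 12
Reactants: 17 (E)-4-hydroxy-4-methylpent-2-enoic acid
Product: 18 S-phenyl (E)-4-hydroxy-4-methylpent-2-enethioate
Conditions: PhSH, DCC, DMAP (cat.), CH2Cl2, 0 °C
Reagents that add atoms: thiophenol, Sc1ccccc1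
Why: Carbodiimide thioesterification (Steglich type): the acid is activated by DCC/DMAP and captured by the thiol, the tertiary hydroxyl is too hindered to compete, the E-configured γ-hydroxy acid cannot lactonize, and the low temperature and the hindered β-carbon should hold back thiol conjugate addition.

Step 13
Reactants: 14 6α-tiglate (ring half); 18 S-phenyl (E)-4-hydroxy-4-methylpent-2-enethioate
Product: 19 target
Conditions: Pd2(dba)3 (2.5 mol%), tri(2-furyl)phosphine (20 mol%), copper(I) diphenylphosphinate (1.3 equiv), degassed THF, rt to 45 °C
Reagents that add atoms: none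
Why: Liebeskind–Srogl-type thioester–organostannane ketone synthesis: Pd(0) inserts into the C(acyl)–S bond of 18 once copper(I) binds the sulfur, the phosphinate on copper takes the trimethyltin group of 14 and hands the C8 vinyl group to palladium, and reductive elimination forms the C8–C9 bond. The closest known reaction type is the copper(I) diphenylphosphinate-mediated, palladium-catalysed coupling of thiol esters with aryl and alkenyl stannanes, with the Stille synthesis of divinyl ketones from acid chlorides as the older relative. No ring is closed and no stereocentre is formed; the E geometry of C10=C11 and the configurations at C5 and C6 should be carried through because the medium is neutral and holds no free base or free thiolate (the sulfur leaves bound to copper). The selectivity needed is chemoselectivity for the thioester C–S bond over the tiglate and over 1,4-addition to either enone, and it rests on the fact that Pd(0)/Cu(I) activates only the thiol ester while the O-ester, the epoxy ketone and the free tertiary alcohol are inert. The tin sits on C8, an exocyclic sp2 carbon bearing only ring C5 and =CH2, so the vinyl group transfers with its position fixed and no regio- or stereochemical question arises at the new bond. Because the dienone is formed in its final oxidation state and without protecting groups, nothing basic, oxidizing or fluoride-based has to be done once it exists.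

Compound list
1 | (R)-(−)-carvone | C=C(C)[C@@H]1CC=C(C)C(=O)C1 | starting material
2 | (1R,5R)-cis-carveol (C1 hydroxyl cis to isopropenyl) | C=C(C)[C@@H]1CC=C(C)[C@H](O)C1 | intermediate
3 | 2β,3β-epoxy-cis-carveol: 1-methyl-4-(prop-1-en-2-yl)-7-oxabicyclo[4.1.0]heptan-2-ol with hydroxyl, epoxide oxygen and isopropenyl all on the β face | C=C(C)[C@@H]1C[C@@H]2O[C@]2(C)[C@H](O)C1 | intermediate
4 | C1 tert-butyldimethylsilyl ether of 3 | C=C(C)[C@@H]1C[C@@H]2O[C@]2(C)[C@H](O[Si](C)(C)C(C)(C)C)C1 | intermediate
5 | secondary ozonide (3-methyl-1,2,4-trioxolan-3-yl group on C5, mixture at the trioxolane carbon) | CC3(OCOO3)[C@@H]1C[C@@H]2O[C@]2(C)[C@H](O[Si](C)(C)C(C)(C)C)C1 | intermediate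
6 | C5β-acetyl-2β,3β-epoxy-1β-silyloxy compound (methyl ketone) | CC(=O)[C@@H]1C[C@@H]2O[C@]2(C)[C@H](O[Si](C)(C)C(C)(C)C)C1 | intermediate
7 | potassium enolate of 6 on the methyl side | C=C([O-])[C@@H]1C[C@@H]2O[C@]2(C)[C@H](O[Si](C)(C)C(C)(C)C)C1.[K+] | intermediate
8 | terminal enol triflate: 1-(ring-C5)vinyl trifluoromethanesulfonate | C=C(OS(=O)(=O)C(F)(F)F)[C@@H]1C[C@@H]2O[C@]2(C)[C@H](O[Si](C)(C)C(C)(C)C)C1 | intermediate
9 | C8 trimethylstannyl alkene, 2β,3β-epoxide, 1β-OTBS | C=C([Sn](C)(C)C)[C@@H]1C[C@@H]2O[C@]2(C)[C@H](O[Si](C)(C)C(C)(C)C)C1 | intermediate
10 | vinylstannane epoxy alcohol (1β-OH) | C=C([Sn](C)(C)C)[C@@H]1C[C@@H]2O[C@]2(C)[C@H](O)C1 | intermediate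
11 | vinylstannane epoxy ketone: 2β,3β-epoxy-5β-[1-(trimethylstannyl)vinyl]-2-methylcyclohexanone | C=C([Sn](C)(C)C)[C@@H]1C[C@@H]2O[C@]2(C)C(=O)C1 | intermediate
12 | sodium C1–C6 enolate of 11 | C=C([Sn](C)(C)C)[C@@H]1C[C@@H]2O[C@]2(C)C([O-])=C1.[Na+] | intermediate
13 | 6α-hydroxy ketone (hydroxyl trans to the C5 substituent and to the epoxide) | C=C([Sn](C)(C)C)[C@@H]1C[C@@H]2O[C@]2(C)C(=O)[C@H]1O | intermediate
14 | 6α-tiglate of 13 (ring half) | C=C([Sn](C)(C)C)[C@@H]1C[C@@H]2O[C@]2(C)C(=O)[C@H]1OC(=O)/C(C)=C/C | intermediate
15 | 2-methylbut-3-en-2-ol | C=CC(C)(C)O | starting material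
16 | acrylic acid | C=CC(=O)O | starting material
17 | (E)-4-hydroxy-4-methylpent-2-enoic acid | CC(C)(O)/C=C/C(=O)O | intermediate
18 | S-phenyl (E)-4-hydroxy-4-methylpent-2-enethioate (chain half) | CC(C)(O)/C=C/C(=O)Sc1ccccc1 | intermediate
19 | target: 2β,3β-epoxy-6α-tigloyloxy-2-methylcyclohexanone bearing at C5β the (E)-6-hydroxy-6-methyl-3-oxohepta-1,4-dien-2-yl chain (2S,3S,5S,6S, carvone numbering) | C=C(C(=O)/C=C/C(C)(C)O)[C@@H]1C[C@@H]2O[C@]2(C)C(=O)[C@H]1OC(=O)/C(C)=C/C | target

Total step count: 13. Longest linear sequence: 11 steps (steps 1 to 10, then step 13).

Steps most likely to fail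

Step 13. The transfer of the α-branched vinyl group from tin to palladium may be slow, because C8 is flanked by ring C5. Protodestannylation, oxidative homocoupling of the stannane, conjugate addition of copper-bound thiolate to the newly formed dienone, or Pd(0)-induced isomerization of the epoxy ketone on prolonged warming could then compete. The fallback reverses the roles of the partners so that the hindered carbon enters by oxidative addition instead of transmetalation. It sets out from 14, which on iododestannylation (I2, CH2Cl2, 0 °C) should give the C8 vinyl iodide F1 with the double bond in place. Separately, 2-methylbut-3-yn-2-ol F2 is hydrostannylated (Bu3SnH, cat. PdCl2(PPh3)2, THF) to (E)-2-methyl-4-(tributylstannyl)but-3-en-2-ol F3. A carbonylative Stille coupling of F1 and F3 (CO, 1–3 atm, Pd2(dba)3, AsPh3, THF, 50 °C), in which C9 comes from carbon monoxide, comes back to the route at 19.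

Step 9. The sodium enolate may decompose before it is oxidized (attack of the C6 carbanion on the C2–O bond of the epoxide, or capture by the sulfonimine by-product), facial selectivity may erode, or the product alkoxide may isomerize before the quench. The fallback moves the oxidation to a neutral species. It sets out from 11, which with LDA in the presence of TMSCl (THF, −78 °C, internal quench, so that the enolate has almost no lifetime) should give the trimethylsilyl enol ether F4. Rubottom oxidation with dimethyldioxirane (acetone/CH2Cl2, −78 to −40 °C) should epoxidize the enol ether on the α face and, after silyl migration, give the 6α-trimethylsilyloxy ketone F5. Citric acid in MeOH removes the silyl group and comes back to the route at 13.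

Step 5. Enolization toward C5 instead of the methyl group, or proton exchange between enolate and unreacted ketone, would give the internal enol triflate and scramble the C5 configuration. The fallback avoids the ketone enolate altogether. It sets out from 6, which is condensed with 2,4,6-triisopropylbenzenesulfonyl hydrazide (THF/MeOH, rt) to the 2,4,6-triisopropylbenzenesulfonylhydrazone F6. A Shapiro reaction (n-BuLi, 2.2 equiv, THF/TMEDA, −78 to 0 °C) should deprotonate the methyl side of the hydrazone dianion and, with loss of nitrogen and sulfinate, give the C8 vinyllithium F7, which is trapped with Me3SnCl. This comes back to the route at 9 and skips 8.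

Further compounds
F1 | step 13 | C8 vinyl iodide of the ring half (iodine in place of the trimethylstannyl group of 14) | C=C(I)[C@@H]1C[C@@H]2O[C@]2(C)C(=O)[C@H]1OC(=O)/C(C)=C/C
F2 | step 13 | 2-methylbut-3-yn-2-ol | C#CC(C)(C)O
F3 | step 13 | (E)-2-methyl-4-(tributylstannyl)but-3-en-2-ol | CCCC[Sn](CCCC)(CCCC)/C=C/C(C)(C)O
F4 | step 9 | trimethylsilyl enol ether of 11 (C1–C6 enol ether) | C=C([Sn](C)(C)C)[C@@H]1C[C@@H]2O[C@]2(C)C(O[Si](C)(C)C)=C1
F5 | step 9 | 6α-trimethylsilyloxy ketone | C=C([Sn](C)(C)C)[C@@H]1C[C@@H]2O[C@]2(C)C(=O)[C@H]1O[Si](C)(C)C
F6 | step 5 | 2,4,6-triisopropylbenzenesulfonylhydrazone of 6 | CC(=NNS(=O)(=O)c3c(C(C)C)cc(C(C)C)cc3C(C)C)[C@@H]1C[C@@H]2O[C@]2(C)[C@H](O[Si](C)(C)C(C)(C)C)C1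
F7 | step 5 | C8 vinyllithium | C=C([Li])[C@@H]1C[C@@H]2O[C@]2(C)[C@H](O[Si](C)(C)C(C)(C)C)C1
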